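Over the 4.0 h of this flask a single-handed free catalyst works on a racemate of left-handed substrate and right-handed substrate, while a solid reagent, none of it dissolved at the start, comes into solution. The zeta run is this same flask, followed up to 120 min.

- zeta: left-handed substrate 19 mM; right-handed substrate 19 mM; solid reagent 19 mM; free catalyst 0.38 mM; the very flask that is asked about, followed so far
- flask: left-handed substrate 19 mM; solid reagent 19.0 mM; free catalyst 0.38 mM; right-handed substrate 19 mM; time 4.0 h

- zeta (time / min: left-handed product / %, right-handed product / %, left-handed substrate / %): 6.00: 0, 1, 47; 20.0: 0, 0, 51; 30.0: 0, 0, 47; 50.0: 6, 2, 43; 80.0: 12, 0, 40; 90.0: 17, 0, 36; 120: 26, 3, 33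

(standard deviation of a reading: 2 percentage points)

- free catalyst is single-handed; left-handed substrate and right-handed substrate are mirror images of each other, charged as a racemate, each of them at the stated concentration
- as a solid, counted per litre of solution: solid reagent
- the numbers in the tables scatter with a standard deviation of 2 percentage points
- at the start none of the solid reagent is in solution
- an excess is below zero if the other one leads

- excess of left-handed product over right-handed product in the product at 25 min
- excess of left-handed product over right-handed product in the product at 4.0 h
- part of the left-handed substrate and right-handed substrate charged together that has reacted at 4.0 h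

I reckoned the end state first. The charge of solid reagent over the two substrates charged together is 50.0%; I called this the reagent ceiling, the limiting-reagent bound on conversion, taking one solid reagent per product formed. The zeta run's pace between 50.0 min and 120 min, carried straight on from the 29.0% of product read last, reaches that ceiling at 190 min, earlier than 4.0 h, so I committed to a conversion close under the ceiling.

The forecast gave 87% (65% to 100%) at 25 min, 85% (72% to 95%) at 4.0 h, and a conversion of 47% (38% to 50%), saying the reagent “caps conversion at 50%”.

The flask gave 95.7%, 94.8% and 43.4%: both excesses higher than forecast, the conversion lower.

    free catalyst + left-handed substrate ⇌ catalyst intermediate A (K = 100 M⁻¹, k = 5.08 M⁻¹ s⁻¹)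
    free catalyst + right-handed substrate ⇌ catalyst intermediate B (K = 25.0 M⁻¹, k = 65.5 M⁻¹ s⁻¹)
    partner + catalyst intermediate A → free catalyst + left-handed product (k = 1.42 M⁻¹ s⁻¹)
    partner + catalyst intermediate B → free catalyst + right-handed product (k = 0.114 M⁻¹ s⁻¹)
    left-handed substrate ⇌ right-handed substrate (k = 2.53 × 10⁻⁴ s⁻¹)
    solid reagent ⇌ partner, rate k6*(cs6 - [partner]) while solid is left; crystals form when [partner] > cs6 (solubility = 10.0 mM, k = 3.81 × 10⁻⁴ s⁻¹)
    2 free catalyst ⇌ resting dimer, settled at all times (K = 815 M⁻¹)

The flask ended 6.6 percentage points under the reagent ceiling: at 4.00 h the solid reagent stood at 0% of its charge, but 2.68 mM of partner was still in solution. The main reason for the excess at 4.0 h is the way back from catalyst intermediate B to free catalyst and right-handed substrate: the run without that way back gives −97.1% against 94.8%. The neighbour flask charged with 7.6 mM of solid reagent has a ceiling of 20.0%, and it reacted 20.0% by 4.00 h, with 0.245 mM of partner in solution.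

The earlier runs and the new flask come from a simulation from invented constants; noise was put on by code.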